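Its constants stand for no real mixture; the result is computed.

Target per side product, the selectivity ratio, is what I follow here. Both products take the second reagent, so at any moment this ratio equals 24.5 times the fraction of the charge standing as intermediate over the fraction still substrate.

| flask | substrate | partner | second reagent | time | remark |
|---|---|---|---|---|---|
| ochre | 0.020 M | 0.100 M (fed, over 16.0 min) | 0.0210 M | 20 min | all but partner at the start; partner goes in evenly over 16.0 min, the run ends at 20 min |
| red | 0.020 M | 0.100 M | 0.0210 M | 20 min | a closed flask charged with all of it at once and left for 20 min |
| green | 0.020 M | 0.100 M | 0.0210 M |  | a single well-mixed tank run continuously and read at steady state, 200 min in it on average |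
| violet | 0.020 M | 0.100 M | 0.0210 M |  | a single well-mixed tank run continuously and read at steady state, 20 min in it on average |

    substrate + second reagent → side product (k1 = 0.00637 L mol⁻¹ s⁻¹)
    substrate + partner → intermediate (k2 = 0.0182 L mol⁻¹ s⁻¹)
    second reagent + intermediate → target (k3 = 0.156 L mol⁻¹ s⁻¹)
    second reagent → decomposed reagent (k4 = 0.00382 s⁻¹)

- the stated concentrations are those of everything mixed, before any reaction; amounts are the same in each set-up
- the feed brings no volume worth counting
- run time (ochre): 20 min

* order of the set-ups by the share of target in all that became target or side product, at the outlet or at the end, highest first (ochre / red / green / violet)
* share of target in all that became target or side product, at the outlet or at the end, ochre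
* share of target in all that became target or side product, at the outlet or at the end, red
* share of target in all that became target or side product, at the outlet or at the end, green
* share of target in all that became target or side product, at the outlet or at the end, violet

While that quotient is small, it grows by 0.109 min⁻¹ per minute with partner as charged. The ratio therefore climbs by 2.67 min⁻¹ per minute of age, and this is my ratio gain. What differs between the flasks is the age.

In red, the second reagent has a mean life of 4.36 min, shorter than the run, so I take that life as the age. That gives a ratio of 11.7, a share of 92.1%.

In ochre, partner arrives over 16.0 min, so the quotient grows with the square of time. Averaging over the reagent's life gives 3.18, a share of 76.1%.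

In the tanks, the age is the mean residence time. Violet gets 53.5, a share of 98.2%, and green gets 535, a share of 99.8%.

I have ignored the drain of intermediate into target. In red its mean life by that step is 5.09 min at charged reagent, a little longer than the reagent's 4.36 min, so the two are of one order and I expect my red ratio to run high.

The forecast gives green > violet > red > ochre, with ochre 63%, red 88%, green 99.6% and violet 96.8%, lower than mine for ochre and red, and holds that “slow partner feed starves intermediate formation”.

The flask gives green > violet > red > ochre, with ochre 62.3%, red 87.7%, green 99.6% and violet 96.8%.

For red, that share means a ratio of 7.13, so my 11.7 from the gain of 2.67 min⁻¹ stands 1.64 times above it. Violet reads 22.9% of the charge as target and 0.762% as side product, a ratio of 30.1, and my 53.5 stands 1.78 times above that reading. My ochre ratio of 3.18 contains the dosing time and the reagent's life but no run time, and ochre left to 200 min gives 62.9%.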